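We reckon in rates.

in all of them: substrate 0.23 M
- epsilon: reagent in the second phase 0.55 equiv; run made earlier
- theta: reagent in the second phase 0.83 equiv; run made earlier
- flask: reagent in the second phase 1.10 equiv; time 6.0 h; volume of the second phase over the first 2.0

| run | time / h | target / % |
|---|---|---|
| epsilon | 0.250 | 0.3 |
| epsilon | 0.417 | 0 |
| epsilon | 0.667 | 1.7 |
| epsilon | 1.00 | 1.0 |
| epsilon | 1.50 | 2.9 |
| epsilon | 2.50 | 4.3 |
| epsilon | 4.00 | 6.6 |
| theta | 0.250 | 0 |
| theta | 0.417 | 0 |
| theta | 0.667 | 0 |
| theta | 1.00 | 2.3 |
| theta | 1.50 | 4.4 |
| theta | 2.50 | 5.5 |
| theta | 4.00 | 8.6 |

(each reading ± 1 percentage point)

- in the second phase: reagent in the second phase; everything else is in the first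
- charges count per volume of the first phase; a concentration in a rate is the amount of a species over the volume of its own phase; every rate counts per litre of the first phase
- the numbers in the tables scatter by 1 percentage point (one standard deviation)
- the earlier runs hold the two phases in the same ratio of volumes as the flask asked about

- spring: doubling the amount of reagent in the second phase, all else as stated
- autumn: doubling the transfer coefficient of the reagent in the second phase, all else as stated

* amount of target at 6.0 h, in percent of the substrate charged
* the change that raises the amount of target at 6.0 h, in percent of the substrate charged most ("none" if none brings more than 2 percentage points) (spring / autumn / none)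
* amount of target at 6.0 h, in percent of the substrate charged, after spring

Step 1, the start. Epsilon makes target at a mean rate of 0.0165 /h up to 4.00 h, counted as a fraction of the substrate charged. The flask holds twice the reagent in the second phase of epsilon, so we need the effect of doubling that charge.

Step 2, the first slowing. From epsilon to theta, the charge rises by a factor 1.51 and the last reading by a factor 1.30. These two readings give an apparent order in reagent of 0.643. We call 1.56 the reagent gain, the factor by which the rate of target rises when the charge of reagent in the second phase doubles. It carries the scatter of 1 percentage point. We therefore reckon a mean rate of 0.0258 /h for the flask up to 4.00 h, which is 0.780 of simple doubling.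

Step 3, the second slowing. Pooling both runs, the rate from 2.50 h to 4.00 h is 0.918 of the rate before 2.50 h, again a reading.

Step 4, the end. We carry that mean rate to 4.00 h and the slowed rate to 6.0 h, which gives 15.0 % of target in the flask. That is 0.758 of what simple doubling without slowing gives. The runs vary the charge and leave the transfer coefficient untouched, so we choose spring and reckon it at 23.5 %.

Step 5, the forecast. It calls the rate “close to first order in reagent” and gives 16.5 %, spring and 29 %, which is higher than our reckoning on both amounts.

Step 6, the flask. It holds 12.3 % of target at 6.0 h.

    reagent in the reaction phase ⇌ reagent in the second phase, rate k1*([reagent in the reaction phase] - [reagent in the second phase]/K1) per volume of the first phase (partition coefficient = 1.60, kL = 0.220 /h)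
    substrate + reagent in the reaction phase → target (k = 5.70 /M/h)
    reagent in the reaction phase + target → over-reacted product (k = 12.0 /M/h)
    substrate + target → side product (k = 0.400 /M/h)
    target ⇌ isomer of the product (K = 0.480, k = 0.180 /h)

Step 7, the gain in use. At 6.00 h, target in the flask is made 1.26 times as fast as it is used up, each step taken net. The best change is spring, which gains 4.7 points against 3.1 points for autumn. The reagent gain applied to 12.3 % gives 19.2 %, and the flask after spring holds 17.0 %. For the neighbour flask, left until 2.5 h, the reagent gain applied to the epsilon reading of 4.3 % gives 6.71 %, and that neighbour holds 7.51 %.

(The data come from a simulation for an exercise, noise included.)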